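**Retrosynthetic overview**
1. 14 ⇐ 13: the six benzyl ethers are removed last, by neutral hydrogenolysis.
2. 13 ⇐ 11 + 12: the (2S) centre is set by ligand-controlled 1,4-arylation of the chromone half only; the flavone half is inert.
3. 11 ⇐ 6 + 7 + 8 (key step): ring C of the flavone and ring C of the chromone close together from the diacetyl biphenol 6 after one-flask aroylation/formylation.
4. 6 ⇐ 3 ⇐ 1: the C8–C8'' biaryl bond comes from iodination and palladium-catalysed homocoupling of a bought acetophenone.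
5. Ring order: rings A and B are bought; then the biaryl bond; then both rings C in one operation; the stereocentre is introduced afterwards.

Assumption: the SMILES fixes only C2 (S) and leaves the hindered C8–C8'' axis open, so the route delivers (2S)-14 as a mixture of the two atropisomers, both matching the given structure (separable by HPLC if one is wanted).

**Step 1**
Reactants: 1 1-[2-hydroxy-4,6-bis(benzyloxy)phenyl]ethanone; 2 N-iodosuccinimide
Product: 3 1-[2-hydroxy-3-iodo-4,6-bis(benzyloxy)phenyl]ethanone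
Conditions: NIS (1.05 equiv), TsOH·H2O (10 mol%), MeCN, 0 °C to rt
Reagents that add atoms: N-iodosuccinimide (2), O=C1CCC(=O)N1I
Why: Electrophilic aromatic iodination; of the two free ring positions, the one ortho to the chelated OH (C3, the future C8) is the less hindered and is the one expected to be iodinated in 2-hydroxy-4,6-dialkoxyacetophenones; no stereocentre is formed.

**Step 2**
Reactants: 3 1-[2-hydroxy-3-iodo-4,6-bis(benzyloxy)phenyl]ethanone (2 equiv); 4 bis(pinacolato)diboron
Product: 6 3,3'-diacetyl-4,4',6,6'-tetrakis(benzyloxy)biphenyl-2,2'-diol (racemic axis), via pinacol boronate 5 (not isolated)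
Conditions: B2pin2 (0.55 equiv), Pd(OAc)2 (5 mol%), SPhos (10 mol%), K3PO4 (3 equiv), 1,4-dioxane/H2O (9:1), 90 °C
Reagents that add atoms: none
Why: One-flask Miyaura borylation/Suzuki–Miyaura homocoupling: about half of 3 is borylated to 5, which couples with the remaining 3, the bulky electron-rich SPhos ligand allowing the tetra-ortho-substituted biaryl; the axis forms racemic, which is accepted.

**Step 3 (key step)**
Reactants: 6 3,3'-diacetyl-4,4',6,6'-tetrakis(benzyloxy)biphenyl-2,2'-diol; 7 4-(benzyloxy)benzoyl chloride; 8 ethyl formate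
Product: 11 5,7-bis(benzyloxy)-8-[5,7-bis(benzyloxy)-4-oxo-4H-chromen-8-yl]-2-[4-(benzyloxy)phenyl]-4H-chromen-4-one, via monodiketone 9 (not isolated), via formyl diketone 10 (not isolated)
Conditions: LiN(SiMe3)2 (7 equiv), THF, −78 to −10 °C; 7 (1.0 equiv), −78 °C to rt; HCO2Et (10 equiv), 0 °C to rt; AcOH quench, water wash (no purification); then TsOH·H2O (20 mol%), toluene, 80 °C
Reagents that add atoms: 4-(benzyloxy)benzoyl chloride (7), O=C(Cl)c1ccc(OCc2ccccc2)cc1; ethyl formate (8), CCOC=O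
Why: Proposed new method: the tetralithio bis(phenoxide–enolate) of 6 is C-aroylated once by 1.0 equiv of 7 (closest known reaction: direct LiN(SiMe3)2-mediated aroylation of 2-hydroxyacetophenone dianions to 1,3-diketones, a one-flask Baker–Venkataraman equivalent), the untouched enolate of the other half then undergoes Claisen formylation with 8 while the stabilised diketonate stays inert, and acid closes both halves by cyclodehydration (the classical flavone and chromone ring closures), so the two pyranone rings form in the same operation through the only free phenol of each half (hence the 8,8'' linkage); mono-aroylation is statistical (about half of the material at best, the symmetric bis-flavone and bis-chromone being removed by chromatography), no stereocentre is formed and the axis stays racemic.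

**Step 4**
Reactants: 11 5,7-bis(benzyloxy)-8-[5,7-bis(benzyloxy)-4-oxo-4H-chromen-8-yl]-2-[4-(benzyloxy)phenyl]-4H-chromen-4-one; 12 4-(benzyloxy)phenylboronic acid
Product: 13 (2S)-5,7-bis(benzyloxy)-8-{5,7-bis(benzyloxy)-2-[4-(benzyloxy)phenyl]-4-oxo-4H-chromen-8-yl}-2-[4-(benzyloxy)phenyl]-2,3-dihydro-4H-chromen-4-one (two atropisomers)
Conditions: 12 (3 equiv), Pd(OCOCF3)2 (10 mol%), (R)-4-tert-butyl-2-(pyridin-2-yl)-4,5-dihydrooxazole [(R)-t-BuPyOx, 12 mol%], NH4PF6 (30 mol%), H2O (5 equiv), ClCH2CH2Cl, 60 °C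
Reagents that add atoms: 4-(benzyloxy)phenylboronic acid (12), OB(O)c1ccc(OCc2ccccc2)cc1
Why: Palladium-catalysed asymmetric conjugate addition of an arylboronic acid to a chromone: the cationic aryl–palladium complex (divalent palladium) of the chiral pyridine–oxazoline delivers the aryl group to the Re face of C2 (giving 2S; the ligand antipode is assigned by analogy with the sense it shows on cyclic enones and is to be confirmed by CD on the first batch), the flavone half with its fully substituted, aryl-conjugated C2 does not react, and the base-free medium prevents retro-oxa-Michael racemisation.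

**Step 5**
Reactants: 13 (2S)-5,7-bis(benzyloxy)-8-{5,7-bis(benzyloxy)-2-[4-(benzyloxy)phenyl]-4-oxo-4H-chromen-8-yl}-2-[4-(benzyloxy)phenyl]-2,3-dihydro-4H-chromen-4-one
Product: 14 (2S)-5,7-dihydroxy-8-[5,7-dihydroxy-2-(4-hydroxyphenyl)-4-oxo-4H-chromen-8-yl]-2-(4-hydroxyphenyl)-2,3-dihydro-4H-chromen-4-one (target)
Conditions: H2 (1 atm), Pd/C (10 wt% palladium on carbon), EtOAc/MeOH (1:1), rt; neutral work-up
Reagents that add atoms: none
Why: Catalytic hydrogenolysis of benzyl aryl ethers under neutral conditions, which neither enolises nor ring-opens the flavanone, so (2S) is kept; the O-benzyl groups cleave much faster than the cyclic C2–O1 bond or the flavone C2=C3 bond is reduced.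

**Compound list**
1 | 1-[2-hydroxy-4,6-bis(benzyloxy)phenyl]ethanone | CC(=O)c1c(O)cc(OCc2ccccc2)cc1OCc1ccccc1 | starting material
2 | N-iodosuccinimide | O=C1CCC(=O)N1I | starting material
3 | 1-[2-hydroxy-3-iodo-4,6-bis(benzyloxy)phenyl]ethanone | CC(=O)c1c(O)c(I)c(OCc2ccccc2)cc1OCc1ccccc1 | intermediate
4 | bis(pinacolato)diboron | CC1(C)OB(OC1(C)C)B1OC(C)(C)C(C)(C)O1 | starting material
5 | 1-[4,6-bis(benzyloxy)-2-hydroxy-3-(4,4,5,5-tetramethyl-1,3,2-dioxaborolan-2-yl)phenyl]ethanone (not isolated) | CC(=O)c1c(O)c(B2OC(C)(C)C(C)(C)O2)c(OCc2ccccc2)cc1OCc1ccccc1 | intermediate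
6 | 3,3'-diacetyl-4,4',6,6'-tetrakis(benzyloxy)biphenyl-2,2'-diol (racemic axis) | CC(=O)c1c(O)c(-c2c(O)c(C(C)=O)c(OCc3ccccc3)cc2OCc2ccccc2)c(OCc2ccccc2)cc1OCc1ccccc1 | intermediate
7 | 4-(benzyloxy)benzoyl chloride | O=C(Cl)c1ccc(OCc2ccccc2)cc1 | starting material
8 | ethyl formate | CCOC=O | starting material
9 | 1-[3'-acetyl-4,4',6,6'-tetrakis(benzyloxy)-2,2'-dihydroxybiphenyl-3-yl]-3-[4-(benzyloxy)phenyl]propane-1,3-dione (not isolated) | CC(=O)c1c(O)c(-c2c(O)c(C(=O)CC(=O)c3ccc(OCc4ccccc4)cc3)c(OCc3ccccc3)cc2OCc2ccccc2)c(OCc2ccccc2)cc1OCc1ccccc1 | intermediate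
10 | 3-{4,4',6,6'-tetrakis(benzyloxy)-3'-[3-(4-(benzyloxy)phenyl)-3-oxopropanoyl]-2,2'-dihydroxybiphenyl-3-yl}-3-oxopropanal (not isolated) | O=CCC(=O)c1c(O)c(-c2c(O)c(C(=O)CC(=O)c3ccc(OCc4ccccc4)cc3)c(OCc3ccccc3)cc2OCc2ccccc2)c(OCc2ccccc2)cc1OCc1ccccc1 | intermediate
11 | 5,7-bis(benzyloxy)-8-[5,7-bis(benzyloxy)-4-oxo-4H-chromen-8-yl]-2-[4-(benzyloxy)phenyl]-4H-chromen-4-one | O=c1ccoc2c1c(OCc1ccccc1)cc(OCc1ccccc1)c2-c1c(OCc2ccccc2)cc(OCc2ccccc2)c2c(=O)cc(-c3ccc(OCc4ccccc4)cc3)oc12 | intermediate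
12 | 4-(benzyloxy)phenylboronic acid | OB(O)c1ccc(OCc2ccccc2)cc1 | starting material
13 | (2S)-5,7-bis(benzyloxy)-8-{5,7-bis(benzyloxy)-2-[4-(benzyloxy)phenyl]-4-oxo-4H-chromen-8-yl}-2-[4-(benzyloxy)phenyl]-2,3-dihydro-4H-chromen-4-one | O=C1C[C@@H](c2ccc(OCc3ccccc3)cc2)Oc2c1c(OCc1ccccc1)cc(OCc1ccccc1)c2-c1c(OCc2ccccc2)cc(OCc2ccccc2)c2c(=O)cc(-c3ccc(OCc4ccccc4)cc3)oc12 | intermediate
14 | (2S)-5,7-dihydroxy-8-[5,7-dihydroxy-2-(4-hydroxyphenyl)-4-oxo-4H-chromen-8-yl]-2-(4-hydroxyphenyl)-2,3-dihydro-4H-chromen-4-one | O=C1C[C@@H](c2ccc(O)cc2)Oc2c1c(O)cc(O)c2-c1c(O)cc(O)c2c(=O)cc(-c3ccc(O)cc3)oc12 | target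

**Totals**
Total step count: 5. Longest linear sequence: 5 (fully linear, 1 → 3 → 6 → 11 → 13 → 14).

**Steps most likely to fail, with fallbacks**

Step 3 (key step). The mono-aroylation is statistical, and two different Claisen condensations must run cleanly in one flask before the double ring closure. The fallback sets out from 6 and comes back at 11. Condensation of both acetyl groups with Me2NCH(OMe)2 (toluene, 100 °C) gives 1,1'-[4,4',6,6'-tetrakis(benzyloxy)-2,2'-dihydroxybiphenyl-3,3'-diyl]bis[(2E)-3-(dimethylamino)prop-2-en-1-one] F3. TsOH·H2O in CH2Cl2/MeOH closes both rings, still in one operation, to 5,5',7,7'-tetrakis(benzyloxy)-8,8'-bi(4H-chromen-4-one) F4. One chromone unit is then arylated at C2 with 12 as limiting reagent in an oxidative Heck-type coupling (Pd(OCOCF3)2, 1,10-phenanthroline, O2, DMF, 80 °C) to give 11, with unreacted F4 recycled. The bis-chromone by-product of step 3 is this same F4 and can be fed into the arylation.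

Step 2. The biaryl is tetra-ortho-substituted, the phenols are free, and the 2,6-dioxygenated boronate 5 is prone to protodeboronation (which only returns 1). The fallback sets out from 3 and comes back at 6. The phenol is capped (NaH, MOMCl, DMF) to give 1-[4,6-bis(benzyloxy)-3-iodo-2-(methoxymethoxy)phenyl]ethanone F1. A classical Ullmann reductive coupling (activated Cu powder, DMF, 150 °C) gives 3,3'-diacetyl-4,4',6,6'-tetrakis(benzyloxy)-2,2'-bis(methoxymethoxy)biphenyl F2. HCl in MeOH/THF at rt removes the two methoxymethyl groups, leaving the benzyl ethers, to give 6.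

Step 4. The chromone is electron-rich and carries a bulky 8-substituent, so rate and enantioselectivity may suffer, and the ligand sense rests on analogy. The fallback sets out from 11 and comes back at 13. Conjugate addition of 12 with the smaller achiral catalyst Pd(OCOCF3)2/2,2'-bipyridine (aqueous AcOH/THF, 60 °C) gives (2RS)-5,7-bis(benzyloxy)-8-{5,7-bis(benzyloxy)-2-[4-(benzyloxy)phenyl]-4-oxo-4H-chromen-8-yl}-2-[4-(benzyloxy)phenyl]-2,3-dihydro-4H-chromen-4-one F5. The (2S) isomers are then isolated by preparative HPLC on a chiral stationary phase (amylose tris(3,5-dimethylphenylcarbamate)) to give 13, so the centre is secured by resolution, not catalysis.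

**Further compounds**
F1 | step 2 | 1-[4,6-bis(benzyloxy)-3-iodo-2-(methoxymethoxy)phenyl]ethanone | CC(=O)c1c(OCOC)c(I)c(OCc2ccccc2)cc1OCc1ccccc1
F2 | step 2 | 3,3'-diacetyl-4,4',6,6'-tetrakis(benzyloxy)-2,2'-bis(methoxymethoxy)biphenyl | CC(=O)c1c(OCOC)c(-c2c(OCOC)c(C(C)=O)c(OCc3ccccc3)cc2OCc2ccccc2)c(OCc2ccccc2)cc1OCc1ccccc1
F3 | step 3 | 1,1'-[4,4',6,6'-tetrakis(benzyloxy)-2,2'-dihydroxybiphenyl-3,3'-diyl]bis[(2E)-3-(dimethylamino)prop-2-en-1-one] | CN(C)/C=C/C(=O)c1c(O)c(-c2c(O)c(C(=O)/C=C/N(C)C)c(OCc3ccccc3)cc2OCc2ccccc2)c(OCc2ccccc2)cc1OCc1ccccc1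
F4 | step 3 | 5,5',7,7'-tetrakis(benzyloxy)-8,8'-bi(4H-chromen-4-one) | O=c1ccoc2c1c(OCc1ccccc1)cc(OCc1ccccc1)c2-c1c(OCc2ccccc2)cc(OCc2ccccc2)c2c(=O)ccoc12
F5 | step 4 | (2RS)-5,7-bis(benzyloxy)-8-{5,7-bis(benzyloxy)-2-[4-(benzyloxy)phenyl]-4-oxo-4H-chromen-8-yl}-2-[4-(benzyloxy)phenyl]-2,3-dihydro-4H-chromen-4-one | O=C1CC(c2ccc(OCc3ccccc3)cc2)Oc2c1c(OCc1ccccc1)cc(OCc1ccccc1)c2-c1c(OCc2ccccc2)cc(OCc2ccccc2)c2c(=O)cc(-c3ccc(OCc4ccccc4)cc3)oc12
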